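The number to carry is 0.900: the capture odds, meaning other capture product made per target made before target has been lost to any great extent, here read from the earliest north-west row. At fixed equivalents it serves as a selectivity factor.

| flask | substrate | first nucleophile | second nucleophile | remark | time |
|---|---|---|---|---|---|
| north-west | 0.62 M | 0.95 equiv | 1.1 equiv | run made earlier |  |
| east | 0.97 M | 0.95 equiv | 1.1 equiv | run made earlier |  |
| flask | 0.44 M | 0.950 equiv | 1.10 equiv |  | 2.0 h |

| run | time / min | other capture product / % | target / % |
|---|---|---|---|
| north-west | 8.00 | 9 | 10 |
| north-west | 20.0 | 14 | 9 |
| north-west | 40.0 | 22 | 6 |
| north-west | 90.0 | 24 | 1 |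
| east | 25.0 | 21 | 9 |
| east | 50.0 | 26 | 6 |
| east | 80.0 | 27 | 0 |
| east | 90.0 | 26 | 0 |

(readings scatter by 1.5 percentage points)

- the earlier runs were read with a standard deviation of 1.5 percentage points

1. share of other capture product in other capture product plus target at 1.0 min
2. share of other capture product in other capture product plus target at 12 min
3. share of other capture product in other capture product plus target at 2.0 h

Down the north-west table, target falls from 10% to 1% while other capture product climbs from 9% to 24%. The share of other capture product in the pair therefore moves on with time: it is 47.4% at 8.00 min, 60.9% at 20.0 min and 96.0% at 90.0 min. The east table opens at 25.0 min with 70.0%, later than the first north-west row, so the odds are read from that north-west row, with the scatter of its readings.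

Across the recipes the equivalents stay the same. If the two nucleophiles compete for one species made from substrate, the odds follow the ratio of the two nucleophile concentrations, and at fixed equivalents substrate concentration cancels from that ratio. This reckoning therefore puts the flask near 47.4% at 1.0 min, between the 8.00 min and 20.0 min shares at 12 min, and high at 2.0 h.

The forecast gives 37% (22% to 48%), 52% and 97%, with “an initial share near 36%, though that extrapolation is uncertain”. At 1.0 min this reckoning stands 10 points above the forecast.

The flask gives 46.2%, 53.2% and 95.4%.

    first nucleophile + target → over-reaction product (k = 0.112 /M/min)
    substrate → intermediate (k = 0.0639 /min)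
    intermediate → side product (k = 0.263 /min)
    first nucleophile + intermediate → target (k = 13.6 /M/min)
    intermediate → solvolysis product (k = 16.0 /min)
    second nucleophile + intermediate → other capture product (k = 9.86 /M/min)

The north-west share behind the capture odds, 47.4%, read at 8.00 min with its scatter, stands beside the flask's 46.2% at 1.0 min. The largest single effect on the flask's later climb is the path from first nucleophile + target to over-reaction product: without that path the flask's share at 2.0 h is 46.4% instead of 95.4%, a shift of 49 points. In the neighbour with 4.40 equiv of second nucleophile, the odds scale by 4.00 to 3.60, a share of 78.3%. That neighbour gives 77.5% at 1.0 min.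

(The readings stem from a simulated flask for an exercise; scatter was added.)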